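**Plan**

- Retrosynthetic cuts: C2–Br (back to a C2 carboxyl, ipso-bromodecarboxylation), C3–S (electrophilic sulfenylation), N1–C7a (nitrene closure of a 2-azidocinnamate), the C2–C3 alkene (aldehyde/azidoacetate condensation) and the aryl–CHO bond (C–H magnesiation of 1,2,3-tribromobenzene).
- Forward order: the benzene ring is bought with its three bromines in place; the pyrrole ring is the only ring formed (step 3, N1–C7a); C3 and then C2 are functionalised afterwards.
- Enabling feature: in the benzo ring only C7 carries hydrogen (C4, C5 and C6 carry bromine), so a 2,3,4-tribromophenyl precursor has a single free ortho carbon and N1–C7a can form at one site only.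
- Stereochemistry: the target has no stereocentre or stereogenic axis; the only stereo element on the way, the Z-alkene of the vinyl azide, is consumed in the ring closure.

Key step: step 3

Remark: the target is achiral, so it is prepared as the structure drawn and no enantiocontrol is needed.

**Route**

Step 1
Reactants: 1 1,2,3-tribromobenzene
Product: 4 2,3,4-tribromobenzaldehyde, via 2,3,4-tribromophenylmagnesium chloride 2 (not isolated), via magnesium hemiaminalate 3 (not isolated)
Conditions: TMPMgCl·LiCl (1.3 equiv), THF, 0 °C → rt; DMF, −20 °C → rt; aq. NH4Cl / 1 M HCl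
Reagents that add atoms: N,N-dimethylformamide, CN(C)C=O
Why: Directed C–H magnesiation with the Knochel–Hauser base takes place at C4 (equivalent to C6), the only kind of ring C–H ortho to bromine and therefore the most acidic, and the arylmagnesium, which unlike an aryllithium should resist halogen dance and aryne formation at these temperatures, undergoes Bouveault formylation with DMF.

Step 2
Reactants: 4 2,3,4-tribromobenzaldehyde; 5 methyl azidoacetate
Product: 7 methyl (Z)-2-azido-3-(2,3,4-tribromophenyl)acrylate, via aldol adduct 6 (not isolated)
Conditions: NaOMe (4 equiv), 5 (4 equiv), MeOH/THF, −15 → 0 °C; aq. NH4Cl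
Reagents that add atoms: none
Why: Knoevenagel-type aldol condensation in which the azidoacetate enolate adds to the aldehyde and the adduct loses hydroxide (E1cB) to the thermodynamically preferred Z-alkene, the sub-zero temperature protecting the azido ester and keeping methoxide from displacing the ortho and para bromines.

Step 3
Reactants: 7 methyl (Z)-2-azido-3-(2,3,4-tribromophenyl)acrylate
Product: 11 methyl 4,5,6-tribromo-1H-indole-2-carboxylate, via 2H-azirine 8 (not isolated), via vinyl nitrene 9 (not isolated), via 7aH-indole 10 (not isolated)
Conditions: xylenes (0.05 M, slow addition of 7), 140 °C, N2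
Reagents that add atoms: none
Why: This is a Hemetsberger–Knittel indole synthesis: on heating, azide 7 loses N2 to give 2H-azirine 8, which opens reversibly to vinyl nitrene 9. The nitrene nitrogen bonds to the free ortho carbon in a 6π 1,5-electrocyclisation that closes the five-membered pyrrole ring through N1–C7a and gives 7aH-indole 10, and a 1,5-hydrogen shift from C7a to nitrogen restores aromaticity. Because the closure is a pericyclic nitrene process and not an electrophilic substitution, the strongly deactivated tribromoarene should be tolerated. No stereocentre is formed, and the alkene geometry of 7 no longer matters once the azirine exists. The only selectivity required is between the two ortho carbons, and the substrate settles it: C2' carries bromine and C6' carries the sole ortho hydrogen, so closure at C6' (the future C7a) should give the 4,5,6-tribromo isomer alone.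

Step 4
Reactants: 11 methyl 4,5,6-tribromo-1H-indole-2-carboxylate
Product: 12 methyl 4,5,6-tribromo-3-(methylsulfanyl)-1H-indole-2-carboxylate
Conditions: MeSSMe (0.6 equiv), SO2Cl2 (0.6 equiv), CH2Cl2, −20 °C; then 11, DMF, 0 °C → rt
Reagents that add atoms: methanesulfenyl chloride, CSCl (made in the flask from dimethyl disulfide, CSSC)
Why: Electrophilic sulfenylation (SEAr) by the reactive sulfenyl chloride occurs at C3, the most nucleophilic carbon of the indole and the only free position of the pyrrole ring while the ester blocks C2.

Step 5
Reactants: 12 methyl 4,5,6-tribromo-3-(methylsulfanyl)-1H-indole-2-carboxylate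
Product: 14 4,5,6-tribromo-3-(methylsulfanyl)-1H-indole-2-carboxylic acid, via lithium carboxylate 13 (not isolated)
Conditions: LiOH·H2O (3 equiv), THF/MeOH/H2O, 45 °C; then 1 M HCl
Reagents that add atoms: lithium hydroxide, [Li+].[OH-]
Why: Saponification of the methyl ester (BAc2) under mild hydroxide conditions should leave the aryl bromides and the thioether untouched, and acidification frees the acid needed for the decarboxylative step.

Step 6
Reactants: 14 4,5,6-tribromo-3-(methylsulfanyl)-1H-indole-2-carboxylic acid
Product: 15 2,4,5,6-tetrabromo-3-(methylsulfanyl)-1H-indole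
Conditions: NBS (1.05 equiv), DMF, 0 °C → rt, dark; aq. Na2S2O3
Reagents that add atoms: N-bromosuccinimide, O=C1CCC(=O)N1Br
Why: Ipso-bromodecarboxylation (Hunsdiecker-type halodecarboxylation, familiar for pyrrole- and indole-2-carboxylic acids) should proceed by attack of Br+ at C2, the resulting C3 cation being stabilised by the sulfur lone pair, and the σ-complex rearomatises by losing CO2 instead of a proton, so bromine ends up where the carboxyl group stood.

**Compound list**

1 | 1,2,3-tribromobenzene | Brc1cccc(Br)c1Br | starting material
2 | 2,3,4-tribromophenylmagnesium chloride (LiCl complex) | Cl[Mg]c1ccc(Br)c(Br)c1Br | intermediate (not isolated)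
3 | chloromagnesium (dimethylamino)(2,3,4-tribromophenyl)methanolate (racemic) | CN(C)C(O[Mg]Cl)c1ccc(Br)c(Br)c1Br | intermediate (not isolated)
4 | 2,3,4-tribromobenzaldehyde | O=Cc1ccc(Br)c(Br)c1Br | intermediate
5 | methyl azidoacetate | COC(=O)CN=[N+]=[N-] | starting material
6 | methyl 2-azido-3-hydroxy-3-(2,3,4-tribromophenyl)propanoate (racemic diastereomer mixture, both converge on 7) | COC(=O)C(N=[N+]=[N-])C(O)c1ccc(Br)c(Br)c1Br | intermediate (not isolated)
7 | methyl (Z)-2-azido-3-(2,3,4-tribromophenyl)acrylate | COC(=O)/C(N=[N+]=[N-])=C/c1ccc(Br)c(Br)c1Br | intermediate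
8 | methyl 2-(2,3,4-tribromophenyl)-2H-azirine-3-carboxylate (racemic) | COC(=O)C1=NC1c1ccc(Br)c(Br)c1Br | intermediate (not isolated)
9 | methyl 2-nitreno-3-(2,3,4-tribromophenyl)acrylate (vinyl nitrene) | COC(=O)C([N])=Cc1ccc(Br)c(Br)c1Br | intermediate (not isolated)
10 | methyl 4,5,6-tribromo-7aH-indole-2-carboxylate (racemic) | COC(=O)C1=NC2C=C(Br)C(Br)=C(Br)C2=C1 | intermediate (not isolated)
11 | methyl 4,5,6-tribromo-1H-indole-2-carboxylate | COC(=O)c1cc2c(Br)c(Br)c(Br)cc2[nH]1 | intermediate
12 | methyl 4,5,6-tribromo-3-(methylsulfanyl)-1H-indole-2-carboxylate | COC(=O)c1[nH]c2cc(Br)c(Br)c(Br)c2c1SC | intermediate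
13 | lithium 4,5,6-tribromo-3-(methylsulfanyl)-1H-indole-2-carboxylate | [Li+].[O-]C(=O)c1[nH]c2cc(Br)c(Br)c(Br)c2c1SC | intermediate (not isolated)
14 | 4,5,6-tribromo-3-(methylsulfanyl)-1H-indole-2-carboxylic acid | OC(=O)c1[nH]c2cc(Br)c(Br)c(Br)c2c1SC | intermediate
15 | 2,4,5,6-tetrabromo-3-(methylsulfanyl)-1H-indole | CSc1c(Br)[nH]c2cc(Br)c(Br)c(Br)c12 | target

**Totals**

Total step count: 6. Longest linear sequence: 6 steps (1 → 4 → 7 → 11 → 12 → 14 → 15).

**Steps most likely to fail**

Step 6. The electrophilic bromine may be intercepted by sulfur (S-bromination, then sulfoxide on work-up), or may attack C3 ipso to sulfur with loss or 1,2-shift of the methylsulfanyl group, instead of attacking the carboxyl-bearing C2. The fallback separates decarboxylation from bromination. Setting out from acid 14, silver-catalysed protodecarboxylation (Ag2CO3 cat., AcOH cat., DMSO, 120 °C) would give 4,5,6-tribromo-3-(methylsulfanyl)-1H-indole F1. Its free C2–H would then be brominated with NBS (1.0 equiv, CH2Cl2, −78 → 0 °C), a substitution in which halogen taken up at sulfur or C3 is relayed to C2 and a proton is lost. This returns to the route at target 15.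

Step 1. Deprotonation of a C–H bond acidified by only one ortho bromine may be incomplete, and forcing it may cause bromine scrambling or aryne formation. The fallback replaces C–H metalation by halogen–metal exchange. Setting out from 1, electrophilic iodination (NIS, TfOH, CH2Cl2, 0 °C → rt) at C4, which is ortho to one bromine and para to another and so the most activated site, would give 1,2,3-tribromo-4-iodobenzene F2. Iodine–magnesium exchange with iPrMgCl·LiCl (THF, −40 °C), selective for iodine over bromine, returns to the route at arylmagnesium 2, which is formylated with DMF as before to give 4.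

Step 4. Electrophilic attack at C3 may be slow, because this carbon is flanked by the 4-bromine and deactivated by the ester and three bromines, so that N-sulfenylation or decay of the sulfenyl chloride takes over. The fallback raises the nucleophilicity of the substrate instead of the electrophilicity of the reagent. Setting out from 11, deprotonation with NaH (DMF, 0 °C) would give sodium 4,5,6-tribromo-2-(methoxycarbonyl)indol-1-ide F3. This ambident anion should be sulfenylated at C3 by S-methyl methanethiosulfonate (0 °C → rt), whose sulfinate leaving group cannot demethylate the ester. This returns to the route at 12.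

**Further compounds**

F1 | step 6 | 4,5,6-tribromo-3-(methylsulfanyl)-1H-indole | CSc1c[nH]c2cc(Br)c(Br)c(Br)c12
F2 | step 1 | 1,2,3-tribromo-4-iodobenzene | Ic1ccc(Br)c(Br)c1Br
F3 | step 4 | sodium 4,5,6-tribromo-2-(methoxycarbonyl)indol-1-ide | COC(=O)c1cc2c(Br)c(Br)c(Br)cc2[n-]1.[Na+]
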